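**Retrosynthetic overview**
1. Ring numbering: C3 carries the hexadecyl chain, C2 and C5 the hydroxyls, C1 and C4 are the carbonyls, C6 carries H. The plan rests on two features: C1-C2-C3-C4 with its three oxygens is the carbon set of a squarate, and C5(O)-C6(H) is the two-carbon unit of an alkoxyalkyne.
2. Last disconnection: both hydroxyls come from the two vinylogous ester groups of 5-ethoxy-3-hexadecyl-2-methoxy-1,4-benzoquinone by hydroxide addition-elimination.
3. Key disconnection C4-C5: the only ring of the target is closed by thermal ring expansion of a 4-hydroxycyclobutenone (Moore rearrangement). The four-membered ring opens to a vinylketene, and its ketene carbon C4 bonds to the ethoxy-bearing carbon C5.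
4. The C5-C6 unit enters as lithium ethoxyacetylide (C1-C6 bond), and the triple bond is semi-hydrogenated to the Z enol ether before heating. In the ynol ether C6 is the nucleophilic carbon and would pair with the electrophilic ketene carbon in a five-membered closure, and ethyl ynol ethers lose ethene by retro-ene reaction near the thermolysis temperature. The dienylketene has a concerted path to C5 only, and Ag2O restores the quinone level.
5. The four-membered ring is bought as dimethyl squarate. Hexadecylmagnesium bromide forms the C3-chain bond, and the six-membered ring forms afterwards by expansion of the four-membered one.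

Key step: step 5

Remark: atom labels C1 to C6 follow the quinone numbering above throughout. The carbinol intermediates are racemic, and their single stereocentre disappears in the ring expansion. The target has no stereocentre.

Step 1
Reactants: 1 1-bromohexadecane
Product: 2 hexadecylmagnesium bromide (THF solution, titrated and used as such)
Conditions: Mg turnings, I2 (cat.), THF, 40-50 °C
Reagents that add atoms: magnesium, [Mg]
Why: Grignard reagent formation by insertion of magnesium into a primary C-Br bond is routine, and slow addition of 1 to excess metal should keep Wurtz coupling low.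

Step 2
Reactants: 2 hexadecylmagnesium bromide; 3 dimethyl squarate (3,4-dimethoxycyclobut-3-ene-1,2-dione)
Product: 5 3-hexadecyl-4-methoxycyclobut-3-ene-1,2-dione, via 4-hexadecyl-4-hydroxy-2,3-dimethoxycyclobut-2-en-1-one 4 (not isolated)
Conditions: 2 (1.05 equiv) added to 3, THF, -78 to -40 °C; 1 M HCl quench; crude 4, conc. HCl (cat.), CH2Cl2, rt
Reagents that add atoms: water, O
Why: Grignard 1,2-addition to one of the two equivalent squarate carbonyls stops at the magnesium alkoxide, and the acid-catalysed allylic transposition of carbinol 4 (ionisation, capture of the methoxy-stabilised cation by water, loss of methanol) is the standard squarate-to-alkylcyclobutenedione sequence that forms the C3-chain bond.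

Step 3
Reactants: 5 3-hexadecyl-4-methoxycyclobut-3-ene-1,2-dione; 6 ethoxyacetylene (ethoxyethyne)
Product: 8 4-(ethoxyethynyl)-2-hexadecyl-4-hydroxy-3-methoxycyclobut-2-en-1-one (racemic), via lithium ethoxyacetylide 7 (not isolated)
Conditions: 6, n-BuLi, THF, -78 °C; then 5, THF, -78 °C; sat. aq. NH4Cl; Et3N-deactivated SiO2
Reagents that add atoms: none
Why: Acetylide 1,2-addition should go to the carbonyl next to the methoxy-bearing carbon, because the other carbonyl is deactivated as the end of the vinylogous ester MeO-C=C-C=O, so the C1-C6 bond forms, the chain sits on the carbon next to the future ketene carbon C4, and the racemic carbinol centre is lost in step 5.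

Step 4
Reactants: 8 4-(ethoxyethynyl)-2-hexadecyl-4-hydroxy-3-methoxycyclobut-2-en-1-one
Product: 9 4-[(Z)-2-ethoxyethenyl]-2-hexadecyl-4-hydroxy-3-methoxycyclobut-2-en-1-one (racemic)
Conditions: H2 (1 atm, stopped after 1 equiv), Pd/CaCO3 poisoned with Pb(OAc)2 (Lindlar catalyst), quinoline, EtOAc, rt; filtration, no contact with acid
Reagents that add atoms: none
Why: Lindlar semi-hydrogenation delivers both hydrogens to one face of the triple bond and so sets the Z enol ether, as in the reduction stage of the Arens-van Dorp enal synthesis with ethoxyethynyl carbinols, while the tetrasubstituted push-pull ring alkene and the ketone should stay untouched and quinoline keeps the medium free of acid.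

Step 5
Reactants: 9 4-[(Z)-2-ethoxyethenyl]-2-hexadecyl-4-hydroxy-3-methoxycyclobut-2-en-1-one
Product: 13 5-ethoxy-3-hexadecyl-2-methoxy-1,4-benzoquinone, via dienylketene 10 (not isolated), via cyclohexadienone 11 (not isolated), via hydroquinone 12 (not isolated)
Conditions: PhMe (0.02 M, degassed, base-washed glass), 110 °C, Ar; cool to rt; Ag2O (1.5 equiv), rt
Reagents that add atoms: none
Why: Heating cleaves the C1-C4 bond of the four-membered ring in a conrotatory 4π electrocyclic opening in which the hydroxyl donor on C1 turns outward, so the ethoxyvinyl group turns inward and lies cis to the ketene in dienylketene 10. The ketene carbon C4 then bonds to the ethoxy-bearing carbon C5 in a disrotatory 6π electrocyclisation, which forms C4-C5 and closes the six-membered carbocycle as cyclohexadienone 11. Enolisation of 11 gives hydroquinone 12, and Ag2O takes 12 to quinone 13 in the same flask. The closest known reaction type is the Moore rearrangement of 4-alkenyl-4-hydroxycyclobutenones to hydroquinones with oxidative work-up. The only new stereocentre, C5 of 11, is transient and is erased on aromatisation, so no stereocontrol is needed. The step needs closure at C5 and not at C6, which the enol ether secures because it offers the ketene a concerted six-electron path to C5 only, it needs outward rotation of the hydroxyl, which the donor character of oxygen secures, and it needs enolisation of 11 to outrun loss of ethanol, which the neutral, acid-free, non-polar medium favours; the place of the chain was fixed in step 3.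

Step 6
Reactants: 13 5-ethoxy-3-hexadecyl-2-methoxy-1,4-benzoquinone
Product: 15 2,5-dihydroxy-3-hexadecyl-1,4-benzoquinone (target), via disodium salt 14 (not isolated)
Conditions: 2 M aq. NaOH, EtOH, reflux, Ar; then 2 M HCl to pH 1-2, 0 °C; filtration, recrystallisation
Reagents that add atoms: sodium hydroxide, [Na+].[OH-]
Why: Each alkoxy group is the ester end of a vinylogous ester of a quinone carbonyl, so hydroxide should replace it by conjugate addition-elimination at C2 and C5 (vinylogous saponification), the delocalised dianion 14 resists further attack, and acid frees 15.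

**Compound list**
1 | 1-bromohexadecane | CCCCCCCCCCCCCCCCBr | starting material
2 | hexadecylmagnesium bromide | CCCCCCCCCCCCCCCC[Mg]Br | intermediate
3 | dimethyl squarate (3,4-dimethoxycyclobut-3-ene-1,2-dione) | COC1=C(OC)C(=O)C1=O | starting material
4 | 4-hexadecyl-4-hydroxy-2,3-dimethoxycyclobut-2-en-1-one (racemic) | CCCCCCCCCCCCCCCCC1(O)C(OC)=C(OC)C1=O | intermediate
5 | 3-hexadecyl-4-methoxycyclobut-3-ene-1,2-dione | CCCCCCCCCCCCCCCCC1=C(OC)C(=O)C1=O | intermediate
6 | ethoxyacetylene | CCOC#C | starting material
7 | lithium ethoxyacetylide | CCOC#C[Li] | intermediate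
8 | 4-(ethoxyethynyl)-2-hexadecyl-4-hydroxy-3-methoxycyclobut-2-en-1-one (racemic) | CCCCCCCCCCCCCCCCC1=C(OC)C(O)(C#COCC)C1=O | intermediate
9 | 4-[(Z)-2-ethoxyethenyl]-2-hexadecyl-4-hydroxy-3-methoxycyclobut-2-en-1-one (racemic) | CCCCCCCCCCCCCCCCC1=C(OC)C(O)(/C=C\OCC)C1=O | intermediate
10 | (3Z,5Z)-6-ethoxy-2-hexadecyl-4-hydroxy-3-methoxyhexa-1,3,5-trien-1-one (dienylketene) | CCCCCCCCCCCCCCCCC(=C=O)/C(OC)=C(O)\C=C/OCC | intermediate
11 | 6-ethoxy-2-hexadecyl-4-hydroxy-3-methoxycyclohexa-2,4-dien-1-one (racemic) | CCCCCCCCCCCCCCCCC1=C(OC)C(O)=CC(OCC)C1=O | intermediate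
12 | 5-ethoxy-3-hexadecyl-2-methoxybenzene-1,4-diol | CCCCCCCCCCCCCCCCc1c(OC)c(O)cc(OCC)c1O | intermediate
13 | 5-ethoxy-3-hexadecyl-2-methoxycyclohexa-2,5-diene-1,4-dione | CCCCCCCCCCCCCCCCC1=C(OC)C(=O)C=C(OCC)C1=O | intermediate
14 | disodium 3-hexadecyl-1,4-benzoquinone-2,5-diolate | CCCCCCCCCCCCCCCCC1=C([O-])C(=O)C=C([O-])C1=O.[Na+].[Na+] | intermediate
15 | 2,5-dihydroxy-3-hexadecylcyclohexa-2,5-diene-1,4-dione | CCCCCCCCCCCCCCCCC1=C(O)C(=O)C=C(O)C1=O | target

**Total step count:** 6
**Longest linear sequence:** 6 steps (1, 2, 5, 8, 9, 13, 15)

**Steps most likely to fail**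

1. Step 5. Three processes can spoil it:
   - ethanol may be lost from the ring-closed dienone before it enolises;
   - part of the material may open with the hydroxyl turning inward and lactonise on the ketene;
   - the allylic carbinol may ionise before the ring opens.

   The fallback takes the C5 oxygen out of the thermal step. It sets out from 5 and comes back at 15. Commercial ethynylmagnesium bromide (THF, -78 °C) adds to the ketone-type carbonyl of 5 and gives 4-ethynyl-2-hexadecyl-4-hydroxy-3-methoxycyclobut-2-en-1-one F1. Heating in toluene or p-xylene brings about the alkynyl Moore rearrangement, in which an unsubstituted alkyne terminus closes to the six-membered ring, and gives 2-hexadecyl-3-methoxy-1,4-benzoquinone F2. Thiele-Winstein acetoxylation (Ac2O, cat. H2SO4) places the new oxygen at C5, the position conjugated to the carbonyl that the methoxy group does not deactivate, and gives 6-hexadecyl-5-methoxybenzene-1,2,4-triyl triacetate F3. Saponification (NaOH, aq. EtOH) frees 6-hexadecyl-5-methoxybenzene-1,2,4-triol F4, which air oxidises in the alkaline medium to 3-hexadecyl-5-hydroxy-2-methoxy-1,4-benzoquinone F5. Continued heating with NaOH as in step 6 displaces the methoxy group, and acidification gives 15.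

2. Step 4. The enol ether may be reduced further, or the acid-labile carbinol may ionise and undergo allylic transposition on the catalyst support or during isolation. The fallback forms the C1-C6 bond with the alkene already in place. It sets out from 5 and comes back at 9. Commercial (Z)-1-bromo-2-ethoxyethene is treated with t-BuLi (2 equiv, Et2O, -78 °C) to give (Z)-2-ethoxyvinyllithium F6. This reagent keeps its geometry at that temperature and adds to the ketone-type carbonyl of 5, giving 9 directly after an NH4Cl quench, so 8 and the hydrogenation are bypassed.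

3. Step 2. The long-chain Grignard reagent may precipitate at low temperature so that addition stalls, and over-addition may set in once the mixture is warmed. The fallback brings the chain in as an sp nucleophile and saturates it afterwards. It sets out from 3 and comes back at 5. Commercial 1-hexadecyne is deprotonated (n-BuLi, THF, -78 °C) to lithium hexadec-1-yn-1-ide F7, which stays in solution at -78 °C and adds once to 3, giving 4-(hexadec-1-yn-1-yl)-4-hydroxy-2,3-dimethoxycyclobut-2-en-1-one F8. The same acid-catalysed transposition (conc. HCl cat., CH2Cl2, rt) gives 3-(hexadec-1-yn-1-yl)-4-methoxycyclobut-3-ene-1,2-dione F9. Hydrogenation of the triple bond (H2, Pd/C, EtOAc) gives 5. The ring alkene is a tetrasubstituted vinylogous ester of the kind that survives hydrogenolysis of benzyl squarates.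

**Further compounds**
F1 | step 5 | 4-ethynyl-2-hexadecyl-4-hydroxy-3-methoxycyclobut-2-en-1-one (racemic) | CCCCCCCCCCCCCCCCC1=C(OC)C(O)(C#C)C1=O
F2 | step 5 | 2-hexadecyl-3-methoxy-1,4-benzoquinone | CCCCCCCCCCCCCCCCC1=C(OC)C(=O)C=CC1=O
F3 | step 5 | 6-hexadecyl-5-methoxybenzene-1,2,4-triyl triacetate | CCCCCCCCCCCCCCCCc1c(OC)c(OC(C)=O)cc(OC(C)=O)c1OC(C)=O
F4 | step 5 | 6-hexadecyl-5-methoxybenzene-1,2,4-triol | CCCCCCCCCCCCCCCCc1c(OC)c(O)cc(O)c1O
F5 | step 5 | 3-hexadecyl-5-hydroxy-2-methoxy-1,4-benzoquinone | CCCCCCCCCCCCCCCCC1=C(OC)C(=O)C=C(O)C1=O
F6 | step 4 | (Z)-2-ethoxyvinyllithium | [Li]/C=C\OCC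
F7 | step 2 | lithium hexadec-1-yn-1-ide | CCCCCCCCCCCCCCC#C[Li]
F8 | step 2 | 4-(hexadec-1-yn-1-yl)-4-hydroxy-2,3-dimethoxycyclobut-2-en-1-one (racemic) | CCCCCCCCCCCCCCC#CC1(O)C(OC)=C(OC)C1=O
F9 | step 2 | 3-(hexadec-1-yn-1-yl)-4-methoxycyclobut-3-ene-1,2-dione | CCCCCCCCCCCCCCC#CC1=C(OC)C(=O)C1=O
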